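## Structural features

The target 16 has two benzene rings at the ends of an unbranched chain of fourteen methylene groups: ring A, a 3-hydroxy-5-methoxyphenyl group, sits on C1 and ring B, a 3,5-dihydroxyphenyl group, on C14. There is no stereocentre, no alkene and no ring other than the two arenes, so no stereocentres stand next to each other and nothing has to be controlled in space. The molecule would be symmetrical but for the single O-methyl group on ring A. Telling that methyl ether apart from three free phenols is the only differentiation problem; it is avoided by buying ring A with the methyl ether in place and carrying the phenols as benzyl ethers, which leave by hydrogenolysis without touching the methyl ether. The fragile parts are the two electron-rich 1,3-dioxygenated rings (easily halogenated, oxidised, or metalated at the carbon between the oxygens) and the free phenols, which are acidic and should appear only at the end. The real difficulty is the tether: fourteen unfunctionalised sp3 carbons offer no handle for bond formation, so a handle must be brought in and later erased to CH2. The key step uses C6, a plain methylene five carbons from ring A (C1 to C5) and eight from ring B (C7 to C14): as C2 of a 1,3-dithiane it can act twice as a carbon nucleophile, and reductive loss of sulfur then returns it to an ordinary methylene.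

## Logic of the disconnections

The first step backwards changes no skeletal bond. The three phenols of 16 are covered as benzyl ethers (giving 15) and C6 regains its two C–S bonds (giving 14). Free phenols would quench every carbanion used to build the chain, and C6 needs an anion-stabilising group while the chain is assembled. The gain is that C6 becomes recognisable as a former nucleophile. The forward step must break two C–S and three benzylic C–O bonds reductively while sparing the aryl methyl ether and both arenes, and sulfur must be gone before a palladium catalyst is used.

In 14 the bonds C5–C6 and C6–C7 are cut, giving the one-carbon unit 10 and the two bromides 5 and 9. The cut is placed at C6 because it divides the chain into a five-carbon and an eight-carbon arm, both of stock length, and because both new bonds then end on one carbon that can be a nucleophile twice. Three pieces of comparable size replace a long linear chain synthesis. The forward step must alkylate 10 twice with two different electrophiles without symmetrical products, and its second metalation must occur at C2 of 12, not on a ring or benzylic ether position.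

In 5 the bond between ring A and C1 is cut, and in 9 the bond between ring B and C14. This leads to the aryl bromides 2 and 6, which become the nucleophiles 4 and 8, and to the symmetrical dibromides 3 and 7, whose second bromine is exactly the leaving group the key step needs. Each arm is thus made in one operation. The demand is monosubstitution of a bifunctional electrophile, met by an excess of 3 or 7 and slow inverse addition.

In 2 the O–benzyl bond is cut, leading to 1. The phenol must be masked because it would protonate 4, and benzyl is chosen so that all three masking groups fall in one final hydrogenolysis; 6 is bought with its benzyl ethers in place. The forward step is a routine O-alkylation with no selectivity issue, since the other oxygen of 1 is already a methyl ether.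

## Other disconnections considered

Alternative 1: The cut goes through ring A, which is traced back to dimethyl malonate A3 and the methyl enone A2, (E)-18-[3,5-bis(benzyloxy)phenyl]octadec-3-en-2-one.
- **Forward key step:** alkoxide-mediated Michael addition of A3 to the β-carbon of A2, then Dieckmann-type closure of the methyl ketone enolate onto one ester, would give the cyclohexanedione ester A1. Hydrolysis and decarboxylation, O-methylation to the vinylogous ester and dehydrogenation would then be needed to reach the aromatic monomethyl ether.
- **In favour:** the annulation is classical, cheap and scalable. The two oxygens of ring A are differentiated by the chemistry itself, so ring A needs no protecting group; on this point the alternative is better than the chosen plan, which must protect and later free the ring A phenol. The stereocentres of A1 vanish on aromatisation, so on stereochemistry the two plans are equal.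
- **Against:** A2 already contains ring B and the whole fourteen-carbon tether, so the chain is left to a long linear sequence before the key step. The late dehydrogenation needs an oxidant or high temperature in the presence of the electron-rich, benzyl-protected ring B and could halogenate or oxidise it, or give mixtures of differently methylated products.
- **Comparison:** both key steps are reliable stepwise anionic C–C bond formations. After the annulation at least four operations would remain, against one after the key step of the chosen plan, which should therefore be clearly ahead in convergence and step economy.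

Alternative 2: Ring B is taken apart so that three ring carbons come from dimethyl 3-oxopentanedioate A6 and three from the alkynoate A5, methyl 17-[3-(benzyloxy)-5-methoxyphenyl]heptadec-2-ynoate.
- **Forward key step:** the sodium enolate of A6 would add to the β-carbon of A5, the second α-carbon would acylate on the alkynoate ester, and tautomerisation would give the dihydroxyisophthalate A4. Saponification with double decarboxylation would then uncover ring B.
- **In favour:** ring B is formed aromatic, so no oxidation step is needed. Both hydroxyls of ring B appear free, so this ring needs no protecting group, which is better than the chosen plan with its two benzyl ethers there. Ring B is symmetrical, so the alternative is the equal of the chosen plan in regiochemical certainty.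
- **Against:** A5 must carry ring A and the whole tether, again built linearly beforehand. Addition of a stabilised enolate to a β-alkyl alkynoate is expected to be sluggish, and closure through oxygen to a pyranone may compete with C-acylation. The two ester groups are ballast to be removed under forcing conditions, and ring A still needs its benzyl group, so a hydrogenolysis remains.
- **Comparison:** the preparation of A5 alone is estimated to need about as many steps as the whole chosen route.

Alternative 3: Ring A is disconnected across two ring bonds into the cyclobutenone A8, 3-{14-[3,5-bis(benzyloxy)phenyl]tetradecyl}cyclobut-2-en-1-one, and methoxyethyne A9.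
- **Forward key step:** on heating, A8 should open in a four-electron electrocyclic reaction to a vinylketene, which adds to A9 in a [2+2] cycloaddition. A second four-electron opening, a six-electron electrocyclisation and tautomerisation would give the phenol A7, the same compound Alternative 1 would reach after its aromatisation.
- **In favour:** no reagent is needed, the conditions are neutral, and the polarity of the ketene and the ynol ether fixes the regiochemistry. The phenol and the methyl ether of ring A are formed directly and differentiated without a protecting group or an oxidation. On this point the alternative is better than the chosen plan and than Alternative 1.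
- **Against:** A8 is not a stock compound and would have to be made in several steps from a terminal alkyne that already carries ring B and the tether; such cyclobutenones are sensitive. A9 is a low-boiling, unstable alkyne that must be generated and used in excess in a closed vessel. Ring B still has to be debenzylated.
- **Comparison:** the thermal cascade is elegant, but the chain problem stays unsolved and the linear step count is estimated to be roughly twice that of the chosen plan.

All three alternatives construct a ring that can be bought and leave the tether to be assembled separately; the chosen plan buys both rings and spends its key step on the tether.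

Key step: step 4

Remark on the chemistry: chain carbons are numbered C1 (bonded to ring A) to C14 (bonded to ring B); all structures of the plan were rechecked against the count 5 + 1 + 8 = 14 methylenes and needed no correction, so the refinements made are the order and stoichiometry of the two alkylations, inverse addition in the two coupling steps and a nickel-then-palladium end game in one operation; Raney Ni is assumed to be W-2 grade kept under ethanol.

## Route

Step 1
Reactants: 1 3-bromo-5-methoxyphenol
Product: 2 1-(benzyloxy)-3-bromo-5-methoxybenzene
Conditions: BnBr (1.1 equiv), K2CO3, DMF, rt
Reagents that add atoms: benzyl bromide, BrCc1ccccc1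
Why: Williamson ether synthesis: the phenoxide formed with K2CO3 displaces bromide from the benzylic halide by SN2, and the aryl bromide and the methyl ether are inert under these conditions.

Step 2
Reactants: 2 1-(benzyloxy)-3-bromo-5-methoxybenzene; 3 1,5-dibromopentane
Product: 5 1-(benzyloxy)-3-(5-bromopentyl)-5-methoxybenzene, via arylmagnesium bromide 4 (not isolated)
Conditions: Mg, I2 (cat.), THF, reflux; then slow addition to 3 (4 equiv), Li2CuCl4 (3 mol %), THF, 0 °C to rt
Reagents that add atoms: none
Why: Magnesium inserts into the aryl C–Br bond to give 4, and in a Kochi-type copper-catalysed cross-coupling (Li2CuCl4 is reduced in the flask to an organocuprate of monovalent copper) the aryl group substitutes one primary bromide of 3, forming the bond between ring A and C1. Slow addition of 4 to a fourfold excess of 3 keeps the second substitution minor, and the surplus 3 is distilled off under vacuum and reused. Benzyl and methyl aryl ethers are inert to Grignard reagents.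

Step 3
Reactants: 6 1,3-bis(benzyloxy)-5-bromobenzene; 7 1,8-dibromooctane
Product: 9 1,3-bis(benzyloxy)-5-(8-bromooctyl)benzene, via arylmagnesium bromide 8 (not isolated)
Conditions: Mg, I2 (cat.), THF, reflux; then slow addition to 7 (4 equiv), Li2CuCl4 (3 mol %), THF, 0 °C to rt
Reagents that add atoms: none
Why: The same sequence as in step 2: magnesium insertion gives 8, and Kochi-type copper-catalysed substitution of one bromide of 7 forms the bond between ring B and C14. Excess 7 and inverse addition again favour the monobromide, and the surplus 7 is removed by short-path distillation under vacuum.

Step 4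
Reactants: 10 1,3-dithiane; 5 1-(benzyloxy)-3-(5-bromopentyl)-5-methoxybenzene; 9 1,3-bis(benzyloxy)-5-(8-bromooctyl)benzene
Product: 14 2-{5-[3-(benzyloxy)-5-methoxyphenyl]pentyl}-2-{8-[3,5-bis(benzyloxy)phenyl]octyl}-1,3-dithiane, via 2-lithio-1,3-dithiane 11 (not isolated), via 2-monoalkyl-1,3-dithiane 12 (not isolated), via 2-lithio-2-alkyl-1,3-dithiane 13 (not isolated)
Conditions: 10 (1.1 equiv), n-BuLi (1.05 equiv), THF, −30 °C; 5 (1.0 equiv), −30 to 0 °C; n-BuLi (1.1 equiv), −30 to −20 °C; 9 (1.2 equiv), −20 °C to rt
Reagents that add atoms: none
Why: n-BuLi removes the C2 proton of 10, which the two sulfur atoms acidify, to give 11, and this carbanion displaces bromide from 5 by SN2 to give 12. The remaining C2–H of 12 is markedly less acidic than that of 10, so 11 is not quenched by 12 to a useful extent and no second alkylation occurs until fresh base is added. A second charge of n-BuLi at −30 to −20 °C converts 12 into 13, which displaces bromide from 9 to give the fully substituted thioketal 14, so that the bonds C5–C6 and C6–C7 are formed in one flask. The closest known reaction type is the Corey–Seebach sequential dialkylation of 1,3-dithiane with two different primary halides, used as a methylene dianion equivalent. No ring is closed and no stereocentre is created, since C2 of the symmetrical dithiane ring carries two identical sulfur branches. The step needs chemoselectivity for the unsymmetrical product: 11 is used in slight excess over 5 so that no 5 is left when the second base charge is added, and the small amount of monoalkyl by-product that surplus 11 forms with 9 is much lighter than 14 and should be separable. It also needs site selectivity in the second metalation (C2–H of 12 against the O–CH2Ph protons and the ring A position between the two oxygens), which low temperature, a titrated base charge and installing first the arm with only one benzyl ether should secure. Both electrophiles are unbranched primary bromides at least five carbons from the arene, so substitution should outrun elimination.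

Step 5
Reactants: 14 2-{5-[3-(benzyloxy)-5-methoxyphenyl]pentyl}-2-{8-[3,5-bis(benzyloxy)phenyl]octyl}-1,3-dithiane
Product: 16 5-[14-(3-hydroxy-5-methoxyphenyl)tetradecyl]benzene-1,3-diol, via tris(benzyl ether) 15 (not isolated)
Conditions: Raney Ni (W-2, excess), EtOH/THF, reflux; filter through Celite; then H2 (1 atm), 10% Pd/C, EtOH/EtOAc, rt
Reagents that add atoms: none
Why: Raney Ni cleaves both C–S bonds of the thioketal with its adsorbed hydrogen (Mozingo reduction), so the linchpin carbon becomes the C6 methylene; sulfur stays on the nickel, which is filtered off before palladium is introduced. Palladium-catalysed hydrogenolysis then cleaves the three benzylic C–O bonds (any that already fall on the nickel lead towards the same product), while the aryl methyl ether and both arenes should be untouched at rt under one atmosphere of hydrogen.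

## Compound list

1 | 3-bromo-5-methoxyphenol | COc1cc(O)cc(Br)c1 | starting material
2 | 1-(benzyloxy)-3-bromo-5-methoxybenzene | COc1cc(Br)cc(OCc2ccccc2)c1 | intermediate
3 | 1,5-dibromopentane | BrCCCCCBr | starting material
4 | [3-(benzyloxy)-5-methoxyphenyl]magnesium bromide | COc1cc(OCc2ccccc2)cc([Mg]Br)c1 | intermediate
5 | 1-(benzyloxy)-3-(5-bromopentyl)-5-methoxybenzene | COc1cc(OCc2ccccc2)cc(CCCCCBr)c1 | intermediate
6 | 1,3-bis(benzyloxy)-5-bromobenzene | Brc1cc(OCc2ccccc2)cc(OCc2ccccc2)c1 | starting material
7 | 1,8-dibromooctane | BrCCCCCCCCBr | starting material
8 | [3,5-bis(benzyloxy)phenyl]magnesium bromide | Br[Mg]c1cc(OCc2ccccc2)cc(OCc2ccccc2)c1 | intermediate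
9 | 1,3-bis(benzyloxy)-5-(8-bromooctyl)benzene | BrCCCCCCCCc1cc(OCc2ccccc2)cc(OCc2ccccc2)c1 | intermediate
10 | 1,3-dithiane | C1CSCSC1 | starting material
11 | 2-lithio-1,3-dithiane | [Li]C1SCCCS1 | intermediate
12 | 2-{5-[3-(benzyloxy)-5-methoxyphenyl]pentyl}-1,3-dithiane | COc1cc(OCc2ccccc2)cc(CCCCCC2SCCCS2)c1 | intermediate
13 | 2-lithio-2-{5-[3-(benzyloxy)-5-methoxyphenyl]pentyl}-1,3-dithiane | COc1cc(OCc2ccccc2)cc(CCCCCC2([Li])SCCCS2)c1 | intermediate
14 | 2-{5-[3-(benzyloxy)-5-methoxyphenyl]pentyl}-2-{8-[3,5-bis(benzyloxy)phenyl]octyl}-1,3-dithiane | COc1cc(OCc2ccccc2)cc(CCCCCC2(CCCCCCCCc3cc(OCc4ccccc4)cc(OCc4ccccc4)c3)SCCCS2)c1 | intermediate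
15 | 1-(benzyloxy)-3-{14-[3,5-bis(benzyloxy)phenyl]tetradecyl}-5-methoxybenzene | COc1cc(OCc2ccccc2)cc(CCCCCCCCCCCCCCc2cc(OCc3ccccc3)cc(OCc3ccccc3)c2)c1 | intermediate
16 | 5-[14-(3-hydroxy-5-methoxyphenyl)tetradecyl]benzene-1,3-diol | COc1cc(O)cc(CCCCCCCCCCCCCCc2cc(O)cc(O)c2)c1 | target

## Step count and least certain steps

Total step count: 5. Longest linear sequence: 4 steps (steps 1, 2, 4 and 5); step 3 supplies the second arm in one step.

**Step 4 (key step).**
- Risk: the second metalation may be incomplete or unselective. n-BuLi could be consumed by deprotonation at the benzylic O–CH2 position (followed by Wittig rearrangement) or at the ring A carbon between the two oxygens faster than it removes the hindered C2–H of 12. Carry-over of unreacted electrophile into the second stage would lead to symmetrical dialkylation.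
- Fallback: setting out from 5 and 9, the same two bonds are made with a linchpin that needs only a mild base. Bis(benzenesulfonyl)methane is alkylated with 5 (NaH, DMF, rt) to give 1-(benzyloxy)-3-[6,6-bis(benzenesulfonyl)hexyl]-5-methoxybenzene F1. A second alkylation with 9 (NaH, NaI cat., DMF, 60 °C) gives 1-(benzyloxy)-3-{14-[3,5-bis(benzyloxy)phenyl]-6,6-bis(benzenesulfonyl)tetradecyl}-5-methoxybenzene F2. Reductive desulfonylation (Mg, MeOH/THF, 50 °C) should give 15, where the route is rejoined; the hydrogenolysis stage of step 5 then leads to 16.

**Step 2.**
- Risk: magnesium insertion into the electron-rich aryl bromide may be sluggish, 4 may homocouple to the biaryl, and the dibromide may be substituted twice; separation of 5 from excess 3 may be incomplete.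
- Fallback: setting out from 2, a Sonogashira coupling with pent-4-yn-1-ol (Pd(PPh3)2Cl2, CuI, Et3N, 70 °C) gives 5-[3-(benzyloxy)-5-methoxyphenyl]pent-4-yn-1-ol F3. Hydrogenation of the triple bond over PtO2 (H2, 1 atm, EtOAc), a catalyst that is poor at benzyl ether hydrogenolysis, gives 5-[3-(benzyloxy)-5-methoxyphenyl]pentan-1-ol F4. An Appel reaction (CBr4, PPh3, CH2Cl2, 0 °C) returns to the route at 5.

**Step 3.**
- Risk: the same processes as in step 2 (slow insertion, homocoupling, double substitution), here with a heavier dibromide that is harder to distil away from the product.
- Fallback: setting out from 6, Sonogashira coupling with oct-7-yn-1-ol (Pd(PPh3)2Cl2, CuI, Et3N, 70 °C) gives 8-[3,5-bis(benzyloxy)phenyl]oct-7-yn-1-ol F5. Hydrogenation over PtO2 gives 8-[3,5-bis(benzyloxy)phenyl]octan-1-ol F6, and an Appel reaction (CBr4, PPh3) returns to the route at 9.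

**Step 5.**
- Risk: C–S cleavage at the fully substituted thioketal carbon may be incomplete on nickel of low activity, the polar product may be lost by adsorption on the large nickel surface, and sulfur species carried through the filtration may poison the palladium so that debenzylation stalls.
- Fallback: setting out from 14, the thioketal is hydrolysed (MeI, CaCO3, MeCN/H2O, 50 °C) to 1-[3-(benzyloxy)-5-methoxyphenyl]-14-[3,5-bis(benzyloxy)phenyl]tetradecan-6-one F7. This is condensed with tosylhydrazide (EtOH, reflux) to N'-{1-[3-(benzyloxy)-5-methoxyphenyl]-14-[3,5-bis(benzyloxy)phenyl]tetradecan-6-ylidene}-4-methylbenzenesulfonohydrazide F8 (C=N geometry undefined and irrelevant). Reduction of the tosylhydrazone (catecholborane, CHCl3, 0 °C; then NaOAc·3H2O, reflux) should give 15, where the route is rejoined free of sulfur; hydrogenolysis over Pd/C as in step 5 then gives 16.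

## Further compounds

F1 | step 4 | 1-(benzyloxy)-3-[6,6-bis(benzenesulfonyl)hexyl]-5-methoxybenzene | COc1cc(OCc2ccccc2)cc(CCCCCC(S(=O)(=O)c2ccccc2)S(=O)(=O)c2ccccc2)c1
F2 | step 4 | 1-(benzyloxy)-3-{14-[3,5-bis(benzyloxy)phenyl]-6,6-bis(benzenesulfonyl)tetradecyl}-5-methoxybenzene | COc1cc(OCc2ccccc2)cc(CCCCCC(CCCCCCCCc2cc(OCc3ccccc3)cc(OCc3ccccc3)c2)(S(=O)(=O)c2ccccc2)S(=O)(=O)c2ccccc2)c1
F3 | step 2 | 5-[3-(benzyloxy)-5-methoxyphenyl]pent-4-yn-1-ol | COc1cc(OCc2ccccc2)cc(C#CCCCO)c1
F4 | step 2 | 5-[3-(benzyloxy)-5-methoxyphenyl]pentan-1-ol | COc1cc(OCc2ccccc2)cc(CCCCCO)c1
F5 | step 3 | 8-[3,5-bis(benzyloxy)phenyl]oct-7-yn-1-ol | OCCCCCCC#Cc1cc(OCc2ccccc2)cc(OCc2ccccc2)c1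
F6 | step 3 | 8-[3,5-bis(benzyloxy)phenyl]octan-1-ol | OCCCCCCCCc1cc(OCc2ccccc2)cc(OCc2ccccc2)c1
F7 | step 5 | 1-[3-(benzyloxy)-5-methoxyphenyl]-14-[3,5-bis(benzyloxy)phenyl]tetradecan-6-one | COc1cc(OCc2ccccc2)cc(CCCCCC(=O)CCCCCCCCc2cc(OCc3ccccc3)cc(OCc3ccccc3)c2)c1
F8 | step 5 | N'-{1-[3-(benzyloxy)-5-methoxyphenyl]-14-[3,5-bis(benzyloxy)phenyl]tetradecan-6-ylidene}-4-methylbenzenesulfonohydrazide | COc1cc(OCc2ccccc2)cc(CCCCCC(=NNS(=O)(=O)c2ccc(C)cc2)CCCCCCCCc2cc(OCc3ccccc3)cc(OCc3ccccc3)c2)c1
A1 | alternative 1 | methyl 6-{14-[3,5-bis(benzyloxy)phenyl]tetradecyl}-2,4-dioxocyclohexane-1-carboxylate | COC(=O)C1C(CCCCCCCCCCCCCCc2cc(OCc3ccccc3)cc(OCc3ccccc3)c2)CC(=O)CC1=O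
A2 | alternative 1 | (E)-18-[3,5-bis(benzyloxy)phenyl]octadec-3-en-2-one | CC(=O)/C=C/CCCCCCCCCCCCCCc1cc(OCc2ccccc2)cc(OCc2ccccc2)c1
A3 | alternative 1 | dimethyl malonate | COC(=O)CC(=O)OC
A4 | alternative 2 | dimethyl 6-{14-[3-(benzyloxy)-5-methoxyphenyl]tetradecyl}-2,4-dihydroxybenzene-1,3-dicarboxylate | COC(=O)c1c(CCCCCCCCCCCCCCc2cc(OC)cc(OCc3ccccc3)c2)cc(O)c(C(=O)OC)c1O
A5 | alternative 2 | methyl 17-[3-(benzyloxy)-5-methoxyphenyl]heptadec-2-ynoate | COC(=O)C#CCCCCCCCCCCCCCCc1cc(OC)cc(OCc2ccccc2)c1
A6 | alternative 2 | dimethyl 3-oxopentanedioate | COC(=O)CC(=O)CC(=O)OC
A7 | alternative 3 | 3-{14-[3,5-bis(benzyloxy)phenyl]tetradecyl}-5-methoxyphenol | COc1cc(O)cc(CCCCCCCCCCCCCCc2cc(OCc3ccccc3)cc(OCc3ccccc3)c2)c1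
A8 | alternative 3 | 3-{14-[3,5-bis(benzyloxy)phenyl]tetradecyl}cyclobut-2-en-1-one | O=C1C=C(CCCCCCCCCCCCCCc2cc(OCc3ccccc3)cc(OCc3ccccc3)c2)C1
A9 | alternative 3 | methoxyethyne | COC#C
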